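## Retrosynthetic overview

1. Target 19 ⇐ ketol 17 by acetylation and desilylation; 17 already holds both rings and all six stereocentres.
2. 17 ⇐ acyclic enal-dialdehyde 15 in one flask: first C6–C2 (amine-catalysed intramolecular Michael, six-membered ring, trans C2/C6), then C4–C5 (carbene-catalysed acyloin closure, cyclopentanone with the C5 oxygen in place).
3. 15 ⇐ methyl ketone 11 + C3 boronate 13 (enol triflate, Suzuki coupling: C1(=CH2)–C2=C3–C4).
4. 11 ⇐ cyclohexene 9 by ozonolysis of C1=C5; the carvone ring is only a stereochemical template for C7–C9 and is opened, C5 leaving the ring.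
5. 9 ⇐ (S)-carvone 1: C7 from the pool; C8/C9 by trans-bromide → cis-epoxide → anti opening with angelic acid 7.

Assumption: locants follow the target skeleton (C1 = ring carbon carrying the exocyclic CH2 C10; C2 and C6 = ring-fusion carbons, C2 next to C1; C3 = CH2; C4 = C=O; C5 = CH–OAc; C7 = CH–iPr; C8 = CH–OH; C9 = CH–O-angelate); 1, 7 and 13 are bought.

## Route

Step 1
Reactants: 1 (S)-(+)-carvone
Product: 2 (5S)-2-methyl-5-(propan-2-yl)cyclohex-2-en-1-one [(S)-carvotanacetone]
Conditions: H2 (1 atm), RhCl(PPh3)3 (2 mol%), toluene, rt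
Reagents that add atoms: none
Why: Homogeneous (Wilkinson) hydrogenation saturates only the unhindered 1,1-disubstituted isopropenyl alkene and leaves the trisubstituted enone alkene, so the C7 stereocentre of the target is taken unchanged from (S)-carvone.

Step 2
Reactants: 2 (S)-carvotanacetone
Product: 4 (5R,6R)-6-bromo-2-methyl-5-(propan-2-yl)cyclohex-2-en-1-one (Br trans to iPr), via TMS dienol ether 3 (not isolated)
Conditions: LDA, THF, −78 °C; TMSCl; then NBS, THF, −78 °C; used crude and cold
Reagents that add atoms: chlorotrimethylsilane C[Si](C)(C)Cl (held in 3 only); N-bromosuccinimide O=C1CCC(=O)N1Br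
Why: Kinetic α′-deprotonation and O-silylation give the cross-conjugated silyl dienol ether, and electrophilic bromination of this silyl enol ether by NBS occurs at C8 on the face anti to the neighbouring isopropyl group, giving the trans bromide.

Step 3
Reactants: 4 trans-bromo ketone
Product: 6 (1R,5R,6S)-2-methyl-5-(propan-2-yl)-7-oxabicyclo[4.1.0]hept-2-ene (epoxide cis to iPr), via trans-bromohydrin 5 (not isolated)
Conditions: NaBH4, CeCl3·7H2O, MeOH, −78 → −20 °C; then K2CO3, MeOH, 0 °C → rt
Reagents that add atoms: none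
Why: Luche 1,2-reduction delivers hydride to the enone face anti to the isopropyl group (the carvone → cis-carveol sense) to give the trans-bromohydrin, whose alkoxide then displaces bromide with inversion at C8 (intramolecular Williamson epoxide closure), placing the epoxide cis to the isopropyl group.

Step 4
Reactants: 6 vinyl epoxide; 7 angelic acid
Product: 8 (1S,5R,6S)-6-hydroxy-2-methyl-5-(propan-2-yl)cyclohex-2-en-1-yl (2Z)-2-methylbut-2-enoate
Conditions: angelic acid (3 equiv), Cs2CO3 (0.2 equiv), MeCN, 45 °C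
Reagents that add atoms: angelic acid 7 C/C=C(/C)C(=O)O
Why: Carboxylic acid opening of the vinyl epoxide is an SN2 anti opening at the allylic carbon C9 (inversion there, C8–O bond retained), which installs the angelate at C9 trans to the C8 hydroxyl that sits cis to the isopropyl group.

Step 5
Reactants: 8 hydroxy angelate
Product: 9 (1S,5R,6S)-6-[(tert-butyldimethylsilyl)oxy]-2-methyl-5-(propan-2-yl)cyclohex-2-en-1-yl (2Z)-2-methylbut-2-enoate
Conditions: TBSOTf, 2,6-lutidine, CH2Cl2, −40 → 0 °C
Reagents that add atoms: tert-butyldimethylsilyl triflate CC(C)(C)[Si](C)(C)OS(=O)(=O)C(F)(F)F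
Why: Silylation with TBSOTf/2,6-lutidine (silyl ether protection) blocks the hindered C8 hydroxyl under non-nucleophilic conditions so that the vicinal angelate cannot migrate once the ring is opened.

Step 6
Reactants: 9 silyl ether
Product: 11 (3R,4S,5R)-4-[(tert-butyldimethylsilyl)oxy]-7,7-dimethoxy-2-oxo-5-(propan-2-yl)heptan-3-yl (2Z)-2-methylbut-2-enoate, via keto aldehyde 10 (not isolated)
Conditions: O3, CH2Cl2/MeOH 4:1, −78 °C (Sudan Red 7B end point); Me2S, −78 °C → rt; then HC(OMe)3, PPTS (cat.), MeOH, rt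
Reagents that add atoms: ozone [O-][O+]=O; trimethyl orthoformate COC(OC)OC
Why: Ozonolysis with reductive work-up cleaves the electron-rich trisubstituted C1=C5 ring alkene much faster than the electron-poor angelate alkene, and acid-catalysed acetalisation then masks only the unhindered C5 aldehyde and not the hindered α-acyloxy methyl ketone; no stereocentre is touched.

Step 7
Reactants: 11 keto acetal
Product: 12 (3R,4S,5R)-4-[(tert-butyldimethylsilyl)oxy]-7,7-dimethoxy-5-(propan-2-yl)-2-{[(trifluoromethyl)sulfonyl]oxy}hept-1-en-3-yl (2Z)-2-methylbut-2-enoate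
Conditions: KHMDS (1.1 equiv), Comins' reagent, THF, −78 °C
Reagents that add atoms: Comins' reagent [N-(5-chloropyridin-2-yl)-bis(trifluoromethanesulfonimide)] FC(F)(F)S(=O)(=O)N(c1ccc(Cl)cn1)S(=O)(=O)C(F)(F)F
Why: Kinetic deprotonation of the methyl ketone at the methyl group and O-sulfonylation with Comins' reagent at −78 °C (enol triflate formation) give the 1,1-disubstituted alkenyl triflate that already holds C10 as the future exocyclic methylene.

Step 8
Reactants: 12 alkenyl triflate; 13 (E)-2-(3,3-diethoxyprop-1-en-1-yl)-4,4,5,5-tetramethyl-1,3,2-dioxaborolane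
Product: 14 (2E,5S,6S,7R)-6-[(tert-butyldimethylsilyl)oxy]-1,1-diethoxy-9,9-dimethoxy-4-methylidene-7-(propan-2-yl)non-2-en-5-yl (2Z)-2-methylbut-2-enoate
Conditions: PdCl2(dppf)·CH2Cl2 (5 mol%), K3PO4, THF/H2O 10:1, rt
Reagents that add atoms: boronate 13 CCOC(OCC)/C=C/B1OC(C)(C)C(C)(C)O1
Why: Suzuki–Miyaura cross-coupling of the alkenyl triflate with the (E)-alkenylboronate proceeds with retention of alkene geometry and joins C1 to the C2–C4 unit as a 2-substituted 1,3-diene.

Step 9
Reactants: 14 bis-acetal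
Product: 15 (2E,5S,6S,7R)-6-[(tert-butyldimethylsilyl)oxy]-4-methylidene-1,9-dioxo-7-(propan-2-yl)non-2-en-5-yl (2Z)-2-methylbut-2-enoate
Conditions: TsOH·H2O (10 mol%), acetone/H2O 10:1, rt; used at once
Reagents that add atoms: water O
Why: Acid-catalysed acetal hydrolysis (transacetalisation to acetone) frees the enal and the saturated aldehyde while the hindered secondary TBS ether and the ester survive these mild conditions.

Step 10
Reactants: 15 enal-dialdehyde
Product: 17 (1R,3aR,5S,6S,7S,7aR)-6-[(tert-butyldimethylsilyl)oxy]-1-hydroxy-4-methylidene-2-oxo-7-(propan-2-yl)octahydro-1H-inden-5-yl (2Z)-2-methylbut-2-enoate, via Michael dialdehyde 16 (not isolated)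
Conditions: α,α-diphenylprolinol TMS ether (20 mol%, the matched enantiomer, leading to 16), PhCO2H (20 mol%), CH2Cl2 (0.02 M), rt; then 3-benzyl-5-(2-hydroxyethyl)-4-methylthiazolium chloride (20 mol%), Et3N (40 mol%), 40 °C, same flask
Reagents that add atoms: none
Why: Proposed new method: the enamine of the saturated C5 aldehyde adds through C6 to the β-carbon C2 of the amine-activated enal (6-exo Michael) through a chair in which iPr, C5 and C3 are equatorial and the two oxygens axial (allylic strain from the methylidene favours the axial 9-ester), which sets C2 and C6 trans with C6 free to epimerise to the equatorial aldehyde and the catalyst shielding the wrong face of C2; the thiazolylidene then forms its Breslow intermediate at the unhindered C4 aldehyde and adds to the α-branched C5 aldehyde to give the 4-ketone/5-carbinol, whose C5 equilibrates under Et3N to the pseudo-equatorial hydroxyl cis to H-6; the closest known reactions are amine-catalysed intramolecular aldehyde-to-enal Michael additions, thiazolium-catalysed cyclisation of 1,5-dialdehydes to 2-hydroxycyclopentanones and sequential amine/carbene Michael–benzoin cascades.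

Step 11
Reactants: 17 ketol
Product: 18 (1R,3aR,5S,6S,7S,7aR)-1-(acetyloxy)-6-[(tert-butyldimethylsilyl)oxy]-4-methylidene-2-oxo-7-(propan-2-yl)octahydro-1H-inden-5-yl (2Z)-2-methylbut-2-enoate
Conditions: Ac2O, pyridine, DMAP (cat.), CH2Cl2, 0 °C
Reagents that add atoms: acetic anhydride CC(=O)OC(C)=O
Why: DMAP-catalysed O-acylation (esterification) of the α-ketol hydroxyl, the only free hydroxyl, gives the acetate in the pseudo-equatorial configuration already fixed thermodynamically at C5.

Step 12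
Reactants: 18 silyl ether
Product: 19 (1R,3aR,5S,6S,7S,7aR)-1-(acetyloxy)-6-hydroxy-4-methylidene-2-oxo-7-(propan-2-yl)octahydro-1H-inden-5-yl (2Z)-2-methylbut-2-enoate (CNP0317011.1)
Conditions: HF·pyridine, pyridine/THF, 0 °C → rt
Reagents that add atoms: none
Why: Fluoride-induced Si–O cleavage (desilylation) with buffered HF·pyridine leaves the ketone, both esters and the exocyclic alkene untouched, and the trans-diaxial 8-OH/9-O-angelate arrangement in the rigid trans-hydrindane prevents acyl migration.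

## Compound list

1 | (S)-(+)-carvone | CC1=CC[C@H](C(C)=C)CC1=O | starting material
2 | (5S)-2-methyl-5-(propan-2-yl)cyclohex-2-en-1-one | CC1=CC[C@H](C(C)C)CC1=O | intermediate
3 | trimethyl{[(3R)-6-methyl-3-(propan-2-yl)cyclohexa-1,5-dien-1-yl]oxy}silane | CC1=CC[C@H](C(C)C)C=C1O[Si](C)(C)C | intermediate (not isolated)
4 | (5R,6R)-6-bromo-2-methyl-5-(propan-2-yl)cyclohex-2-en-1-one | CC1=CC[C@H](C(C)C)[C@@H](Br)C1=O | intermediate
5 | (1R,5R,6R)-6-bromo-2-methyl-5-(propan-2-yl)cyclohex-2-en-1-ol | CC1=CC[C@H](C(C)C)[C@@H](Br)[C@@H]1O | intermediate (not isolated)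
6 | (1R,5R,6S)-2-methyl-5-(propan-2-yl)-7-oxabicyclo[4.1.0]hept-2-ene | CC1=CC[C@H](C(C)C)[C@@H]2O[C@H]12 | intermediate
7 | angelic acid, (2Z)-2-methylbut-2-enoic acid | C/C=C(/C)C(=O)O | starting material
8 | (1S,5R,6S)-6-hydroxy-2-methyl-5-(propan-2-yl)cyclohex-2-en-1-yl (2Z)-2-methylbut-2-enoate | CC1=CC[C@H](C(C)C)[C@H](O)[C@H]1OC(=O)/C(C)=C\C | intermediate
9 | (1S,5R,6S)-6-[(tert-butyldimethylsilyl)oxy]-2-methyl-5-(propan-2-yl)cyclohex-2-en-1-yl (2Z)-2-methylbut-2-enoate | CC1=CC[C@H](C(C)C)[C@H](O[Si](C)(C)C(C)(C)C)[C@H]1OC(=O)/C(C)=C\C | intermediate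
10 | (3R,4S,5R)-4-[(tert-butyldimethylsilyl)oxy]-2,7-dioxo-5-(propan-2-yl)heptan-3-yl (2Z)-2-methylbut-2-enoate | CC(=O)[C@H](OC(=O)/C(C)=C\C)[C@@H](O[Si](C)(C)C(C)(C)C)[C@@H](C(C)C)CC=O | intermediate (not isolated)
11 | (3R,4S,5R)-4-[(tert-butyldimethylsilyl)oxy]-7,7-dimethoxy-2-oxo-5-(propan-2-yl)heptan-3-yl (2Z)-2-methylbut-2-enoate | CC(=O)[C@H](OC(=O)/C(C)=C\C)[C@@H](O[Si](C)(C)C(C)(C)C)[C@@H](C(C)C)CC(OC)OC | intermediate
12 | (3R,4S,5R)-4-[(tert-butyldimethylsilyl)oxy]-7,7-dimethoxy-5-(propan-2-yl)-2-{[(trifluoromethyl)sulfonyl]oxy}hept-1-en-3-yl (2Z)-2-methylbut-2-enoate | C=C(OS(=O)(=O)C(F)(F)F)[C@H](OC(=O)/C(C)=C\C)[C@@H](O[Si](C)(C)C(C)(C)C)[C@@H](C(C)C)CC(OC)OC | intermediate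
13 | (E)-2-(3,3-diethoxyprop-1-en-1-yl)-4,4,5,5-tetramethyl-1,3,2-dioxaborolane | CCOC(OCC)/C=C/B1OC(C)(C)C(C)(C)O1 | starting material
14 | (2E,5S,6S,7R)-6-[(tert-butyldimethylsilyl)oxy]-1,1-diethoxy-9,9-dimethoxy-4-methylidene-7-(propan-2-yl)non-2-en-5-yl (2Z)-2-methylbut-2-enoate | C=C(/C=C/C(OCC)OCC)[C@H](OC(=O)/C(C)=C\C)[C@@H](O[Si](C)(C)C(C)(C)C)[C@@H](C(C)C)CC(OC)OC | intermediate
15 | (2E,5S,6S,7R)-6-[(tert-butyldimethylsilyl)oxy]-4-methylidene-1,9-dioxo-7-(propan-2-yl)non-2-en-5-yl (2Z)-2-methylbut-2-enoate | C=C(/C=C/C=O)[C@H](OC(=O)/C(C)=C\C)[C@@H](O[Si](C)(C)C(C)(C)C)[C@@H](C(C)C)CC=O | intermediate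
16 | (1S,3R,4R,5S,6S)-6-[(tert-butyldimethylsilyl)oxy]-4-formyl-2-methylidene-3-(2-oxoethyl)-5-(propan-2-yl)cyclohexyl (2Z)-2-methylbut-2-enoate | C=C1[C@H](CC=O)[C@@H](C=O)[C@H](C(C)C)[C@H](O[Si](C)(C)C(C)(C)C)[C@H]1OC(=O)/C(C)=C\C | intermediate (not isolated)
17 | (1R,3aR,5S,6S,7S,7aR)-6-[(tert-butyldimethylsilyl)oxy]-1-hydroxy-4-methylidene-2-oxo-7-(propan-2-yl)octahydro-1H-inden-5-yl (2Z)-2-methylbut-2-enoate | C=C1[C@@H]2CC(=O)[C@H](O)[C@H]2[C@H](C(C)C)[C@H](O[Si](C)(C)C(C)(C)C)[C@H]1OC(=O)/C(C)=C\C | intermediate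
18 | (1R,3aR,5S,6S,7S,7aR)-1-(acetyloxy)-6-[(tert-butyldimethylsilyl)oxy]-4-methylidene-2-oxo-7-(propan-2-yl)octahydro-1H-inden-5-yl (2Z)-2-methylbut-2-enoate | C=C1[C@@H]2CC(=O)[C@H](OC(C)=O)[C@H]2[C@H](C(C)C)[C@H](O[Si](C)(C)C(C)(C)C)[C@H]1OC(=O)/C(C)=C\C | intermediate
19 | (1R,3aR,5S,6S,7S,7aR)-1-(acetyloxy)-6-hydroxy-4-methylidene-2-oxo-7-(propan-2-yl)octahydro-1H-inden-5-yl (2Z)-2-methylbut-2-enoate | C=C1[C@@H]2CC(=O)[C@H](OC(C)=O)[C@H]2[C@H](C(C)C)[C@H](O)[C@H]1OC(=O)/C(C)=C\C | target

## Step count and risks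

Total step count: 12. Longest linear sequence: 12 steps from (S)-carvone 1 (7 and 13 are bought).

**Step 10 (bicyclisation).** Three things can go wrong:
- the enamine can attack the δ-carbon C10 instead of the β-carbon C2; both close a six-membered ring, and precedent with β-unsubstituted dienals favours β-attack;
- the diastereoselection at C2/C6 can be low;
- the carbene can be slow to engage two aliphatic aldehydes.

Fallback: starting from 15, run only the amine-catalysed Michael step and isolate dialdehyde 16. Close the five-membered ring reductively with SmI2 (THF, −78 °C, pinacol coupling) to the cis-4,5-diol F1. Oxidise the less hindered C4 carbinol with IBX (1.1 equiv, DMSO, rt); a misplaced ketol moves to the less strained 4-ketone through the enediol on brief Et3N treatment. This comes back to the route at 17.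

**Step 3 (reduction and epoxide closure).** Hydride may add anti to the C–Br bond and give the cis-bromohydrin, which cannot close. Base can also strip HBr from 4 and aromatise it to carvacrol.

Fallback: starting from 4, displace bromide with cesium formate (DMF, 0 °C, SN2 with inversion at C8) to give the cis-formyloxy ketone F2. Luche reduction then places the C9 hydroxyl cis to the formate, giving hydroxy formate F3 (here the polar and steric preferences agree). Mitsunobu esterification with angelic acid 7 (PPh3, DIAD, toluene, 0 °C) inverts C9 to the angelate formate F4. NH3 in MeOH at 0 °C removes only the formate. This comes back to the route at 8 without passing through epoxide 6.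

**Step 8 (Suzuki coupling).** Pd(0) can ionise the allylic angelate of 12 or of 14 to a π-allyl complex; the triflate formation before it is also base-sensitive.

Fallback: starting from 11, add (E)-3,3-diethoxyprop-1-enylcerium dichloride (from (E)-1-bromo-3,3-diethoxyprop-1-ene, t-BuLi, then CeCl3, THF, −78 °C, cold quench) to the methyl ketone to give the tertiary alcohol F5. Dehydrate with Burgess reagent (toluene, 50 °C); syn elimination can use only the methyl hydrogens or the deactivated C9–H, so the methylidene forms. This comes back to the route at 14 without palladium and without triflate 12.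

Further compounds
F1 | step 10 | (1R,2S,3aR,5S,6S,7S,7aR)-6-[(tert-butyldimethylsilyl)oxy]-1,2-dihydroxy-4-methylidene-7-(propan-2-yl)octahydro-1H-inden-5-yl (2Z)-2-methylbut-2-enoate (cis-4,5-diol, drawn as the α,α isomer) | C=C1[C@@H]2C[C@H](O)[C@H](O)[C@H]2[C@H](C(C)C)[C@H](O[Si](C)(C)C(C)(C)C)[C@H]1OC(=O)/C(C)=C\C
F2 | step 3 | (1S,6R)-3-methyl-2-oxo-6-(propan-2-yl)cyclohex-3-en-1-yl formate (formate cis to iPr) | CC1=CC[C@H](C(C)C)[C@H](OC=O)C1=O
F3 | step 3 | (1S,2R,6R)-2-hydroxy-3-methyl-6-(propan-2-yl)cyclohex-3-en-1-yl formate | CC1=CC[C@H](C(C)C)[C@H](OC=O)[C@@H]1O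
F4 | step 3 | (1S,5R,6S)-6-(formyloxy)-2-methyl-5-(propan-2-yl)cyclohex-2-en-1-yl (2Z)-2-methylbut-2-enoate | CC1=CC[C@H](C(C)C)[C@H](OC=O)[C@H]1OC(=O)/C(C)=C\C
F5 | step 8 | (2E,5R,6S,7R)-6-[(tert-butyldimethylsilyl)oxy]-1,1-diethoxy-4-hydroxy-9,9-dimethoxy-4-methyl-7-(propan-2-yl)non-2-en-5-yl (2Z)-2-methylbut-2-enoate (mixture of C4 carbinol epimers) | CC(O)(/C=C/C(OCC)OCC)[C@H](OC(=O)/C(C)=C\C)[C@@H](O[Si](C)(C)C(C)(C)C)[C@@H](C(C)C)CC(OC)OC
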